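**Strategy.** Ring C is closed last, on an achiral precursor, at the bond between the C3 methylene and the C4 carbonyl carbon. The O1–C2(H)(aryl)–C3H2–C4(=O)–C4a array of the dihydropyranone is read as the product of adding an aldehyde C–H bond across an enol ether. An enantioselective rhodium-catalysed intramolecular hydroacylation joins the formyl carbon on ring A to the terminal carbon of a 1-aryloxy-1-arylethene. In one operation this closes ring C, creates the ketone and sets the only stereocentre (C2). The precursor is a 2-(1-arylvinyloxy)-4,6-bis(methoxymethoxy)benzaldehyde, made by copper-mediated O-alkenylation of a phloroglucinaldehyde derivative with a 1-(7-prenylbenzofuran-5-yl)vinylboronate.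

Key step: step 8

Assumption: the sense of induction of the chiral rhodium catalyst in step 8 cannot be predicted with confidence; the ligand enantiomer that proves to favour the 2S product is the one to be used.

**Step 1**
Reactants: 1 2,4,6-trihydroxybenzaldehyde
Product: 2 2-hydroxy-4,6-bis(methoxymethoxy)benzaldehyde
Conditions: MOMCl (2.2 equiv), iPr2NEt (2.5 equiv), CH2Cl2, 0 °C to rt
Reagents that add atoms: chloromethyl methyl ether, COCCl
Why: O-alkylation (MOM ether formation) of the two more nucleophilic hydroxyls should leave free the one that is hydrogen-bonded to the formyl group.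

**Step 2**
Reactants: 3 3-bromo-4-hydroxybenzaldehyde
Product: 4 3-bromo-4-hydroxy-5-iodobenzaldehyde
Conditions: NIS (1.05 equiv), p-TsOH·H2O (10 mol%), MeCN, rt
Reagents that add atoms: N-iodosuccinimide, O=C1CCC(=O)N1I
Why: Electrophilic aromatic iodination can only go to the one free position ortho to the phenol, since the para position carries the formyl group.

**Step 3**
Reactants: 4 3-bromo-4-hydroxy-5-iodobenzaldehyde
Product: 7 7-bromo-1-benzofuran-5-carbaldehyde, via silylalkynylphenol 5 (not isolated), via ethynylphenol 6 (not isolated)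
Conditions: ethynyltrimethylsilane (1.1 equiv), PdCl2(PPh3)2 (2 mol%), CuI (4 mol%), Et3N, THF, rt; then TBAF (1.5 equiv), 60 °C
Reagents that add atoms: ethynyltrimethylsilane, C#C[Si](C)(C)C
Why: Sonogashira coupling should occur only at the C–I bond, which adds to zerovalent palladium far faster than C–Br, and fluoride desilylation followed by copper-assisted 5-endo-dig hydroalkoxylation of the ortho-ethynylphenol should then close the furan ring.

**Step 4**
Reactants: 7 7-bromo-1-benzofuran-5-carbaldehyde
Product: 8 7-(3-methylbut-2-en-1-yl)-1-benzofuran-5-carbaldehyde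
Conditions: tributyl(3-methylbut-2-en-1-yl)stannane (1.2 equiv), Pd(PPh3)4 (5 mol%), DMF, 100 °C
Reagents that add atoms: tributyl(3-methylbut-2-en-1-yl)stannane, CCCC[Sn](CCCC)(CCCC)CC=C(C)C
Why: Stille coupling should give the linear prenyl arene, because reductive elimination from the (1,1-dimethylallyl)palladium intermediate takes place at its unsubstituted terminus, and the aldehyde and furan ring are inert.

**Step 5**
Reactants: 8 7-(3-methylbut-2-en-1-yl)-1-benzofuran-5-carbaldehyde
Product: 9 5-ethynyl-7-(3-methylbut-2-en-1-yl)-1-benzofuran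
Conditions: dimethyl (1-diazo-2-oxopropyl)phosphonate (1.3 equiv), K2CO3 (2 equiv), MeOH, rt
Reagents that add atoms: dimethyl (1-diazo-2-oxopropyl)phosphonate, COP(=O)(OC)C(=[N+]=[N-])C(C)=O
Why: The Ohira–Bestmann variant of the Seyferth–Gilbert homologation should convert the non-enolisable aryl aldehyde into the terminal alkyne under mild base that leaves the prenyl group untouched.

**Step 6**
Reactants: 9 5-ethynyl-7-(3-methylbut-2-en-1-yl)-1-benzofuran
Product: 10 4,4,5,5-tetramethyl-2-{1-[7-(3-methylbut-2-en-1-yl)-1-benzofuran-5-yl]ethenyl}-1,3,2-dioxaborolane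
Conditions: B2pin2 (1.1 equiv), CuCl (5 mol%), SIMes·HCl (5 mol%; SIMes = 1,3-dimesitylimidazolidin-2-ylidene), NaOtBu (12 mol%), MeOH (2 equiv), THF, −50 °C to rt
Reagents that add atoms: bis(pinacolato)diboron, CC1(C)OB(OC1(C)C)B1OC(C)(C)C(C)(C)O1
Why: Copper-catalysed alpha-selective protoboration of a terminal aryl alkyne should place boron on the aryl-bearing carbon by syn addition of the N-aryl carbene copper boryl and protonation of the alkenylcopper by methanol, while the trisubstituted alkene and the benzofuran do not react.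

**Step 7**
Reactants: 2 2-hydroxy-4,6-bis(methoxymethoxy)benzaldehyde; 10 4,4,5,5-tetramethyl-2-{1-[7-(3-methylbut-2-en-1-yl)-1-benzofuran-5-yl]ethenyl}-1,3,2-dioxaborolane
Product: 11 2,4-bis(methoxymethoxy)-6-({1-[7-(3-methylbut-2-en-1-yl)-1-benzofuran-5-yl]ethenyl}oxy)benzaldehyde
Conditions: Cu(OAc)2 (2 equiv), Et3N (4 equiv), 4 Å MS, CH2Cl2, dry air, rt
Reagents that add atoms: none
Why: Chan–Lam oxidative C–O coupling of the phenol with the alkenylboronate under divalent copper should form the aryl 1-arylvinyl ether at room temperature with weak base, conditions that preserve the aldehyde, the MOM ethers and the prenyl group.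

**Step 8**
Reactants: 11 2,4-bis(methoxymethoxy)-6-({1-[7-(3-methylbut-2-en-1-yl)-1-benzofuran-5-yl]ethenyl}oxy)benzaldehyde
Product: 12 (2S)-5,7-bis(methoxymethoxy)-2-[7-(3-methylbut-2-en-1-yl)-1-benzofuran-5-yl]-2,3-dihydro-4H-chromen-4-one
Conditions: [Rh(cod)Cl]2 (2.5 mol%), DTBM-SEGPHOS (5.5 mol%) of the handedness that delivers the 2S flavanone, NaB[3,5-(CF3)2C6H3]4 (6 mol%), 1,2-dichloroethane, 60 °C
Reagents that add atoms: none
Why: Proposed new method: cationic monovalent rhodium inserts into the formyl C–H bond of 11 to give an acyl hydride of trivalent rhodium, the tethered 1,1-disubstituted enol ether inserts into Rh–H with the hydride going to the aryl- and oxygen-bearing carbon (the future C2), and C–C reductive elimination from the seven-membered acyl–alkyl rhodacycle forms the C3–C4 bond and releases the catalyst. The closest known reaction type is the rhodium/bisphosphine-catalysed endo- and enantioselective intramolecular hydroacylation of 1,1-disubstituted alkenes held ortho to an aryl aldehyde (2-(1-arylvinyl)benzaldehydes to 3-arylindanones, 2-(2-substituted allyl)benzaldehydes to 3-substituted tetralones); an oxygen-tethered 1-arylvinyl ether giving a flavanone has not been shown. Ring C is closed in the 6-endo-trig mode. The C2 stereocentre is set when the hydride is transferred to one enantioface of the alkene, and that face is chosen by the chiral bisphosphine on rhodium (catalyst control, no other stereocentre being present). The step needs endo over exo regioselectivity and hydroacylation over decarbonylation: the exo path would require reductive elimination at a fully substituted carbon to give a 2-aryl-2-methylbenzofuran-3-one and is sterically disfavoured, the alkene has no allylic hydrogen and so cannot isomerise away, and the ortho MOM oxygen can hold the acyl hydride as a chelate against loss of CO. The neutral conditions avoid base-induced opening of the flavanone ring, so the C2 configuration should persist.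

**Step 9**
Reactants: 12 (2S)-5,7-bis(methoxymethoxy)-2-[7-(3-methylbut-2-en-1-yl)-1-benzofuran-5-yl]-2,3-dihydro-4H-chromen-4-one
Product: 13 (2S)-5,7-dihydroxy-2-[7-(3-methylbut-2-en-1-yl)-1-benzofuran-5-yl]-2,3-dihydro-4H-chromen-4-one
Conditions: 3 M aq HCl, MeOH, 50 °C
Reagents that add atoms: none
Why: Acid-catalysed cleavage of the MOM acetals by transacetalisation to methanol should free both phenols without touching C2, since no base is present and the prenyl and benzofuran units tolerate dilute HCl at moderate temperature.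

**Compound list**
1 | 2,4,6-trihydroxybenzaldehyde | O=Cc1c(O)cc(O)cc1O | starting material
2 | 2-hydroxy-4,6-bis(methoxymethoxy)benzaldehyde | O=Cc1c(O)cc(OCOC)cc1OCOC | intermediate
3 | 3-bromo-4-hydroxybenzaldehyde | O=Cc1ccc(O)c(Br)c1 | starting material
4 | 3-bromo-4-hydroxy-5-iodobenzaldehyde | O=Cc1cc(Br)c(O)c(I)c1 | intermediate
5 | 3-bromo-4-hydroxy-5-[(trimethylsilyl)ethynyl]benzaldehyde | O=Cc1cc(Br)c(O)c(C#C[Si](C)(C)C)c1 | intermediate (not isolated)
6 | 3-bromo-5-ethynyl-4-hydroxybenzaldehyde | O=Cc1cc(Br)c(O)c(C#C)c1 | intermediate (not isolated)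
7 | 7-bromo-1-benzofuran-5-carbaldehyde | O=Cc1cc(Br)c2occc2c1 | intermediate
8 | 7-(3-methylbut-2-en-1-yl)-1-benzofuran-5-carbaldehyde | O=Cc1cc(CC=C(C)C)c2occc2c1 | intermediate
9 | 5-ethynyl-7-(3-methylbut-2-en-1-yl)-1-benzofuran | C#Cc1cc(CC=C(C)C)c2occc2c1 | intermediate
10 | 4,4,5,5-tetramethyl-2-{1-[7-(3-methylbut-2-en-1-yl)-1-benzofuran-5-yl]ethenyl}-1,3,2-dioxaborolane | C=C(B1OC(C)(C)C(C)(C)O1)c1cc(CC=C(C)C)c2occc2c1 | intermediate
11 | 2,4-bis(methoxymethoxy)-6-({1-[7-(3-methylbut-2-en-1-yl)-1-benzofuran-5-yl]ethenyl}oxy)benzaldehyde | O=Cc1c(OC(=C)c2cc(CC=C(C)C)c3occc3c2)cc(OCOC)cc1OCOC | intermediate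
12 | (2S)-5,7-bis(methoxymethoxy)-2-[7-(3-methylbut-2-en-1-yl)-1-benzofuran-5-yl]-2,3-dihydro-4H-chromen-4-one | CC(C)=CCc1cc([C@@H]2CC(=O)c3c(OCOC)cc(OCOC)cc3O2)cc2ccoc12 | intermediate
13 | (2S)-5,7-dihydroxy-2-[7-(3-methylbut-2-en-1-yl)-1-benzofuran-5-yl]-2,3-dihydro-4H-chromen-4-one | CC(C)=CCc1cc([C@@H]2CC(=O)c3c(O)cc(O)cc3O2)cc2ccoc12 | target

**Step count.** Total: 9 steps. Longest linear sequence: 8 steps (steps 2 to 9, from compound 3).

**Steps most likely to fail**

Step 8 (key step). The acyl rhodium hydride may lose CO faster than the hindered enol ether inserts, insertion may take the exo course, or facial selectivity may be poor. The fallback closes the same C3–C4 bond by known azolium umpolung with the stereocentre set beforehand; it sets out from alkyne 9 and phenol 2 and comes back at 12. Gold-catalysed oxidation of 9 (Ph3PAuNTf2, 8-methylquinoline N-oxide, MsOH, 1,2-dichloroethane, rt) should give 2-oxo-2-[7-(3-methylbut-2-en-1-yl)-1-benzofuran-5-yl]ethyl methanesulfonate F1. Asymmetric transfer hydrogenation (RuCl[(R,R)-TsDPEN](p-cymene), HCO2H/Et3N) should give (2S)-2-hydroxy-2-[7-(3-methylbut-2-en-1-yl)-1-benzofuran-5-yl]ethyl methanesulfonate F2. Mitsunobu etherification with 2 (PPh3, DIAD, toluene, 0 °C, inversion) should give (2R)-2-[2-formyl-3,5-bis(methoxymethoxy)phenoxy]-2-[7-(3-methylbut-2-en-1-yl)-1-benzofuran-5-yl]ethyl methanesulfonate F3. Intramolecular alkylation of the Breslow intermediate (thiazolium precatalyst, DBU, 1,4-dioxane), a reaction known for salicylaldehyde 2-sulfonyloxyethyl ethers giving chroman-4-ones, should then deliver 12.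

Step 7. Transmetalation of the hindered alpha-aryl alkenylboronate may be slow, the chelating salicylaldehyde-type phenoxide may sequester copper, and protodeboronation may take over. The fallback builds the enol ether by conjugate-type addition to a haloalkyne; it sets out from alkyne 9 and phenol 2 and comes back at 11. Bromination of 9 (NBS, AgNO3 cat., acetone, rt) should give 5-(bromoethynyl)-7-(3-methylbut-2-en-1-yl)-1-benzofuran F4. Addition of the phenoxide of 2 (K2CO3, DMF, 110 °C) at the aryl-bearing alkyne carbon should give 2-({(Z)-2-bromo-1-[7-(3-methylbut-2-en-1-yl)-1-benzofuran-5-yl]ethenyl}oxy)-4,6-bis(methoxymethoxy)benzaldehyde F5. Palladium-catalysed hydrodebromination (Pd(PPh3)4, Bu3SnH, THF, rt) should then give 11.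

Step 6. With the electron-rich aryl alkyne, boryl cupration may lose its alpha-selectivity and give the beta-boryl styrene. The fallback reaches the same boronate by hydroalumination; it sets out from alkyne 9 and comes back at 10. Nickel-catalysed alpha-selective hydroalumination (DIBAL-H, Ni(dppp)Cl2 3 mol%, THF, rt) should give bis(2-methylpropyl){1-[7-(3-methylbut-2-en-1-yl)-1-benzofuran-5-yl]ethenyl}alumane F6, which is quenched in the same flask with 2-methoxy-4,4,5,5-tetramethyl-1,3,2-dioxaborolane to give 10.

**Further compounds**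
F1 | step 8 | 2-oxo-2-[7-(3-methylbut-2-en-1-yl)-1-benzofuran-5-yl]ethyl methanesulfonate | CC(C)=CCc1cc(C(=O)COS(C)(=O)=O)cc2ccoc12
F2 | step 8 | (2S)-2-hydroxy-2-[7-(3-methylbut-2-en-1-yl)-1-benzofuran-5-yl]ethyl methanesulfonate | CC(C)=CCc1cc([C@H](O)COS(C)(=O)=O)cc2ccoc12
F3 | step 8 | (2R)-2-[2-formyl-3,5-bis(methoxymethoxy)phenoxy]-2-[7-(3-methylbut-2-en-1-yl)-1-benzofuran-5-yl]ethyl methanesulfonate | CC(C)=CCc1cc([C@@H](Oc2cc(OCOC)cc(OCOC)c2C=O)COS(C)(=O)=O)cc2ccoc12
F4 | step 7 | 5-(bromoethynyl)-7-(3-methylbut-2-en-1-yl)-1-benzofuran | BrC#Cc1cc(CC=C(C)C)c2occc2c1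
F5 | step 7 | 2-({(Z)-2-bromo-1-[7-(3-methylbut-2-en-1-yl)-1-benzofuran-5-yl]ethenyl}oxy)-4,6-bis(methoxymethoxy)benzaldehyde | Br/C=C(\Oc1cc(OCOC)cc(OCOC)c1C=O)c1cc(CC=C(C)C)c2occc2c1
F6 | step 6 | bis(2-methylpropyl){1-[7-(3-methylbut-2-en-1-yl)-1-benzofuran-5-yl]ethenyl}alumane | CC(C)=CCc1cc(C(=C)[Al](CC(C)C)CC(C)C)cc2ccoc12
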